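The midnight and summer runs differ in precatalyst, 0.12 mM against 0.50 mM, and our flask lies between them.

the same everywhere: left-handed substrate 0.050 M; right-handed substrate 0.050 M; impurity 2.6 mM; added ligand 41 mM

| run | partner | free catalyst | precatalyst | remark | time |
|---|---|---|---|---|---|
| midnight | 0.11 M | 7 mM | 0.12 mM | run made earlier |  |
| summer | 0.11 M | 7 mM | 0.50 mM | run made earlier |  |
| flask | 0.110 M | 7.0 mM | 0.25 mM |  | 2.5 d |

| run | time / h | left-handed product / % | right-handed product / % | left-handed substrate / % |
|---|---|---|---|---|
| midnight | 10.0 | 49.2 | 4.1 | 0 |
| midnight | 20.0 | 50.3 | 7.8 | 0 |
| midnight | 25.0 | 50.1 | 9.7 | 0.3 |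
| midnight | 40.0 | 50.1 | 13.6 | 0 |
| summer | 3.00 | 46.0 | 2.0 | 4.0 |
| summer | 6.00 | 49.5 | 2.7 | 0 |
| summer | 15.0 | 50.2 | 6.3 | 0.2 |
| summer | 40.0 | 50.0 | 13.8 | 0 |

(scatter of a reading: 0.3 percentage points)

* left-handed product and right-handed product together, in percent of the left-handed substrate and right-handed substrate charged together, at 2.5 d
* excess of left-handed product over right-handed product in the product at 2.5 d
* whether the exchange between left-handed substrate and right-handed substrate keeps pace with the reaction: how far the product's excess at 2.5 d gets from its value without exchange to its value with instant exchange (above 80% keeps pace, below 20% hardly takes part, else lags behind)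

- free catalyst is single-handed; left-handed substrate and right-handed substrate are mirror images of each other, charged as a racemate, each of them at the stated concentration
- an excess is below zero if the other one leads

Precatalyst need not be known well: at 40.0 h the right-handed product reads 13.6% and 13.8%, a gap less than the scatter of 0.3 percentage points. The left-handed product need not be known well either: at that time it reads 50.1% and 50.0%, close to the left-handed share of the charge. Those readings show no right-handed substrate crossing over beyond the scatter, so we take the exchange to hardly take part. The right-handed product does matter: it enters y one for one and must be carried 1.50 times past the last reading.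

So we work with what is left. Once the left-handed substrate is gone, reading 0% at 40.0 h in the midnight run, partner and right-handed substrate fall in equal steps. For a rate first order in each, with the catalyst held steady, ln(c(partner)/c(right-handed substrate)) then climbs on a straight line. Counting from zero as if that loss came at once, the midnight run gives 0.00151 h⁻¹ and the summer run 0.00154 h⁻¹. The log-ratio slope g, the rise of that logarithm per unit time, is their mean, 0.00153 h⁻¹.

From 1.20 the ratio reaches 1.31 at 2.5 d, which means 0.0183 M of right-handed product, or 18.3%. Our reckoning is y 68.3% and eP 46.5%. An error in that product moves eP twice as far as y.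

The forecast gives 68.4%, 46.2% and hardly takes part, on a rate “first order in remaining right-handed substrate and in remaining partner”. It stands 0.10 points from ours in y and 0.30 points in eP.

    partner + free catalyst + right-handed substrate → free catalyst + right-handed product (k = 0.696 L² mol⁻² min⁻¹)
    racemization catalyst + impurity → spent catalyst (k = 323 L mol⁻¹ min⁻¹)
    partner + precatalyst → racemization catalyst + spent reagent (k = 0.0296 L mol⁻¹ min⁻¹)
    free catalyst + added ligand ⇌ idle complex, settled at all times (K = 26.0 L mol⁻¹)
    partner + free catalyst + left-handed substrate → free catalyst + left-handed product (k = 52.6 L² mol⁻² min⁻¹)
    left-handed substrate + racemization catalyst ⇌ right-handed substrate + racemization catalyst, rate k6*[racemization catalyst]*[left-handed substrate] forward; the back reaction follows from the equilibrium constant (k = 2.63 L mol⁻¹ min⁻¹)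

The flask gives 68.0%, 47.1% and hardly takes part. The exchange gets 0.12% of the way to the instant-exchange excess. The neighbour with 0.070 M of added ligand holds 37.0% free catalyst at 2.50 d, against 50.6% in the flask. Scaled by that ratio, g becomes 0.00111 h⁻¹, the ratio reaches 1.28, and we reckon 14.7% right-handed product, where that neighbour stands at 14.5%.

(The readings were generated by integration with constants of no real substance.)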